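**Abbreviations and remark on the chemistry:** TBS = tert-butyldimethylsilyl, TIPS = triisopropylsilyl; the glycerol side-chain carbons are called C7 (benzylic), C8 (ether-bearing) and C9 (primary). The ester-bearing carbon of 27 is configurationally labile and is drawn as its trans epimer.

## Analysis of the target

The target is built from four phenylpropane units. Its core is a trans-α,β-dibenzyl-γ-butyrolactone. The α-benzyl ring (ring B) is the aryl ether of a guaiacylglycerol unit (ring A, side chain C7–C9). The β-benzyl ring (ring C) is the benzo ring of a 2-aryl-3-hydroxymethyl-2,3-dihydrobenzofuran (ring D) that carries a 4-hydroxy-3-methoxyphenyl group (ring E) at C2.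

There are six stereocentres in three pairs: C7/C8 of the glycerol chain (7R,8S, erythro), the lactone carbons (αR,βR, trans) and C2/C3 of ring D (2S,3R, trans). Within a pair the centres are adjacent and can control each other. The pairs are separated by aryl rings and methylene groups, so each pair needs its own source of absolute configuration.

The sensitive sites are the two para-hydroxybenzylic C–O bonds (C7–OH next to ring A, C2–O next to ring E), which ionise to quinone methides under acid, base or oxidants. The β-aryl ether at C8, the epimerisable lactone and the easily dehydrogenated dihydrobenzofuran are also sensitive. The hard parts are the erythro aryl ether, the trans-dihydrobenzofuran with a free phenol, and a convergent union that disturbs neither.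

The strategy rests on one structural fact. C2 of ring D is benzylic to ring E, para to the phenolic oxygen of ring E, and bonded to the phenolic oxygen of ring C. The C2–O bond is therefore the bond that forms when a para-quinone methide of ring E is captured by the ring C phenol. The ring C carbon para to that oxygen bears the lactone side chain; as a bromine atom it first blocks ring C against oxidation and then serves as the handle for attaching the lactone.

## Retrosynthetic reasoning

**45 ⇒ 44.** The last cut is at five O–Si bonds. All hydroxyl groups stay silylated to the end, so that the two para-hydroxybenzylic C–O bonds of 45 appear only in the final, buffered desilylation.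

**44 ⇒ 28 + 42.** The bond between the lactone α-carbon and the benzylic carbon of ring B is cut. It divides the molecule into two halves of similar size, each holding complete stereochemical pairs: lactone 28 (ring D pair and β-centre) and benzylic bromide 42 (erythro pair). The forward reaction is alkylation of lithium enolate 43, which must place the new benzyl group trans to the β-substituent; the β-centre shields one face.

**28 ⇒ 27 ⇒ 20 + 24 (24 ⇒ 21 + 22).** The bond between ring C and its benzylic CH2 is cut. Aryl bromide 20 becomes the nucleophile and the doubly activated cyclopropane 24 the three-carbon electrophile. The β-centre is bought from epichlorohydrin 22 and carried through 23 and 24. The activating ester is removed (27 → 28) before the union with 42, because the hot dealkoxycarbonylation is better run on the smaller molecule and because direct alkylation of 43 sets the α-centre cleanly.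

**20 ⇒ 19 ⇒ 17 (key disconnection).** The C2–O bond of ring D is cut. Bisphenol 17 holds only the C3 centre. The forward reaction oxidises ring E to quinone methide 18 and lets the ring C phenol close ring D, creating C2 under control of C3. This removes the need for a second, independent stereocontrol element in ring D.

**17 ⇒ 16 ⇒ 15 ⇒ 14 ⇒ 12 + 4.** The bond between the stereocentre and the benzylic carbon of ring E is cut. Alkylation of the enolate 13 of arylacetyl imide 12 with benzylic bromide 4 sets the centre by auxiliary control. Reduction, silylation of the primary alcohol and selective release of the two phenols then lead to 17.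

**12 ⇒ 9 + 10; 9 ⇒ 7 ⇒ 6 ⇒ 5; 4 ⇒ 3 ⇒ 2 ⇒ 1.** The imide comes from arylacetic acid 9 and oxazolidinone 10. Acid 9 is the one-carbon homologue of the commercial bromo aldehyde 5, reached through silyl ether 6, enol ether 7 and aldehyde 8. Bromide 4 comes from vanillin 1 through aldehyde 2, which is used a second time as ring A.

**42 ⇒ 41 ⇒ 40 ⇒ 39 ⇒ 38 ⇒ 37.** The benzylic bromide is traced to methyl ester 40. The erythro alcohol 39 is obtained from the threo alcohol 37 by oxidation to ketone 38 and chelation-controlled reduction. An auxiliary-controlled syn aldol delivers only the threo series, so C7 is corrected after C8 has been fixed.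

**37 ⇒ 36 ⇒ 35 ⇒ 33 + 2; 33 ⇒ 31 + 10; 31 ⇒ 29 + 30.** The C7–C8 bond is cut by an aldol addition of the aryloxyacetyl imide 33 to aldehyde 2 (through boron enolate 34), which fixes C8 absolutely. The O–C8 bond is cut back to methyl vanillate 29 and bromoacetic acid 30; the ester of 29 is the latent benzylic carbon of ring B.

## Alternatives that were turned down

**Alternative 1:** Both bonds at the lactone are cut at once. The lithium derivative of aryl dithiane A3 would add to the chiral menthyloxybutenolide A2 anti to the menthyloxy group, and the enolate would be benzylated in the same flask by a bromide of the type of 42, giving A1.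
- For it: three components are joined in one operation and both lactone centres are relayed from a single acetal centre. On convergence at the lactone it is stronger than the chosen route, which spends steps 15, 16 and 27 on the same two bonds.
- Against it: A1 still carries a dithiane and an acetal. Desulfurisation with Raney Ni would have to spare three benzylic C–O bonds (ring D C2–O, the C7 silyl ether, the aryl ether region). The acetal carbon must then be taken down to CH2 by hydrolysis, reduction and relactonisation. Trapping a hindered enolate next to a quaternary dithiane carbon with a large bromide is also demanding.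
- Comparison: it does not address ring D at all, so the dihydrobenzofuran would still need the chosen key step. The chosen route offers mild late steps in its place.

**Alternative 2:** The C2–C3 bond of ring D is cut. The aryldiazoacetate A5 would lose N2 on a chiral dirhodium tetracarboxylate (divalent rhodium); the carbenoid would insert into the benzylic O–CH2 bond, and alkoxide equilibration would give the trans ester A4.
- For it: the stereochemistry is catalytic and A4 is reached in fewer steps than 19, with no stoichiometric auxiliary. On step count and atom economy it is the stronger plan.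
- Against it: both centres depend on catalyst recognition of a substrate with an ortho methoxy group and a very electron-rich benzyl ether, where oxonium ylide formation and hydride transfer compete. The kinetic isomer is usually cis. Its epimerisation passes through an ester enolate that can expel the ring C phenoxide and scramble C2. The ester must afterwards be reduced and protected.
- Comparison: the chosen route sets C3 with a predictable sense at the alcohol oxidation level and sets C2 by a closure that is trans both kinetically and thermodynamically.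

**Alternative 3:** The lactone C–O bond is cut. The cyclobutanone A7 would undergo desymmetrising Baeyer–Villiger oxidation with a peracid under a trivalent scandium Lewis acid and a chiral N,N'-dioxide ligand, giving A6, which is identical with 28.
- For it: the β-centre is made catalytically, and the organometallic step 15 is avoided.
- Against it: A7 needs at least three steps from 20 (allylation, ketene cycloaddition, dechlorination) against two for 28. A peracid meets two trioxygenated arenes and a benzylic ether. The catalyst must find the diastereotopic CH2 in a substrate that already has two remote centres.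
- Comparison: the chosen route reaches the same compound with the β-centre taken from 22. Ring D is again left unanswered.

Key step: step 12

## Steps

Step 1
Reactants: 1 vanillin (4-hydroxy-3-methoxybenzaldehyde)
Product: 2 4-[(tert-butyldimethylsilyl)oxy]-3-methoxybenzaldehyde
Conditions: TBSCl, imidazole, DMF, 0 °C → rt
Reagents that add atoms: tert-butyldimethylsilyl chloride, CC(C)(C)[Si](C)(C)Cl
Why: Imidazole-promoted O-silylation of the phenol; the aldehyde is inert and 2 serves both as precursor of the ring E bromide and as the ring A aldehyde.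

Step 2
Reactants: 2 4-[(tert-butyldimethylsilyl)oxy]-3-methoxybenzaldehyde
Product: 3 {4-[(tert-butyldimethylsilyl)oxy]-3-methoxyphenyl}methanol
Conditions: NaBH4, EtOH/THF, 0 °C
Reagents that add atoms: none
Why: Borohydride reduction of the aryl aldehyde; short contact at 0 °C should keep the aryl silyl ether intact.

Step 3
Reactants: 3 {4-[(tert-butyldimethylsilyl)oxy]-3-methoxyphenyl}methanol
Product: 4 [4-(bromomethyl)-2-methoxyphenoxy](tert-butyl)dimethylsilane
Conditions: CBr4, PPh3, CH2Cl2, 0 °C
Reagents that add atoms: carbon tetrabromide, BrC(Br)(Br)Br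
Why: Appel reaction under neutral conditions, which avoids acid that would ionise the electron-rich benzylic position; the bromide is used at once.

Step 4
Reactants: 5 5-bromo-2-hydroxy-3-methoxybenzaldehyde
Product: 6 5-bromo-2-[(tert-butyldimethylsilyl)oxy]-3-methoxybenzaldehyde
Conditions: TBSCl, imidazole, DMF, rt
Reagents that add atoms: tert-butyldimethylsilyl chloride, CC(C)(C)[Si](C)(C)Cl
Why: Silylation masks the acidic phenol for the ylide and enolate steps; an aryl TBS ether can later be removed by carbonate in methanol beside an alkyl TBS ether.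

Step 5
Reactants: 6 5-bromo-2-[(tert-butyldimethylsilyl)oxy]-3-methoxybenzaldehyde
Product: 7 [4-bromo-2-methoxy-6-(2-methoxyethenyl)phenoxy](tert-butyl)dimethylsilane (E/Z mixture)
Conditions: MeOCH2PPh3Cl, KN(SiMe3)2, THF, 0 °C → rt
Reagents that add atoms: (methoxymethyl)triphenylphosphonium chloride, COC[P+](c1ccccc1)(c1ccccc1)c1ccccc1.[Cl-]
Why: Wittig reaction with the methoxymethylene ylide adds the one carbon needed for the arylacetic acid; the alkene geometry is irrelevant.

Step 6
Reactants: 7 [4-bromo-2-methoxy-6-(2-methoxyethenyl)phenoxy](tert-butyl)dimethylsilane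
Product: 9 2-{5-bromo-2-[(tert-butyldimethylsilyl)oxy]-3-methoxyphenyl}acetic acid, via arylacetaldehyde 8 (not isolated)
Conditions: HCO2H, CH2Cl2/H2O, rt; then NaClO2, NaH2PO4, 2-methyl-2-butene, t-BuOH/H2O, 0 °C → rt
Reagents that add atoms: water, O; sodium chlorite, [Na+].[O-]Cl=O
Why: Acid hydrolysis of the enol ether followed at once by Pinnick oxidation, because arylacetaldehydes enolise and self-condense on storage; the alkene scavenger keeps hypochlorite away from the electron-rich ring.

Step 7
Reactants: 9 2-{5-bromo-2-[(tert-butyldimethylsilyl)oxy]-3-methoxyphenyl}acetic acid; 10 (R)-4-benzyl-2-oxazolidinone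
Product: 12 (4R)-4-benzyl-3-(2-{5-bromo-2-[(tert-butyldimethylsilyl)oxy]-3-methoxyphenyl}acetyl)oxazolidin-2-one, via mixed pivalic anhydride 11 (not isolated)
Conditions: PivCl, Et3N, THF, −20 °C; then LiCl, 10, rt
Reagents that add atoms: none
Why: N-acylation of the oxazolidinone through the mixed pivalic anhydride with LiCl activation; no strong base is needed, so the aryl silyl ether is safe.

Step 8
Reactants: 12 (4R)-4-benzyl-3-(2-{5-bromo-2-[(tert-butyldimethylsilyl)oxy]-3-methoxyphenyl}acetyl)oxazolidin-2-one; 4 [4-(bromomethyl)-2-methoxyphenoxy](tert-butyl)dimethylsilane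
Product: 14 (4R)-4-benzyl-3-[(2R)-2-{5-bromo-2-[(tert-butyldimethylsilyl)oxy]-3-methoxyphenyl}-3-{4-[(tert-butyldimethylsilyl)oxy]-3-methoxyphenyl}propanoyl]oxazolidin-2-one, via sodium enolate 13 (not isolated)
Conditions: NaN(SiMe3)2, THF, −78 °C; then 4, −78 → −40 °C
Reagents that add atoms: none
Why: Evans alkylation; the chelated sodium Z-enolate is benzylated on the face opposite the C4 benzyl group of the (R)-auxiliary, which sets the (2R) centre that becomes C3 of ring D.

Step 9
Reactants: 14 (4R)-4-benzyl-3-[(2R)-2-aryl-3-arylpropanoyl]oxazolidin-2-one as named in step 8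
Product: 15 (2R)-2-{5-bromo-2-[(tert-butyldimethylsilyl)oxy]-3-methoxyphenyl}-3-{4-[(tert-butyldimethylsilyl)oxy]-3-methoxyphenyl}propan-1-ol
Conditions: LiBH4, MeOH (1 equiv), THF, 0 °C
Reagents that add atoms: none
Why: Reductive cleavage of the imide at the exocyclic carbonyl gives the primary alcohol and returns the auxiliary; the weakly basic hydride should not epimerise the benzylic centre.

Step 10
Reactants: 15 (2R)-2,3-diarylpropan-1-ol as named in step 9
Product: 16 tert-butyl{[(2R)-2-{5-bromo-2-[(tert-butyldimethylsilyl)oxy]-3-methoxyphenyl}-3-{4-[(tert-butyldimethylsilyl)oxy]-3-methoxyphenyl}propyl]oxy}dimethylsilane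
Conditions: TBSCl, imidazole, DMF, rt
Reagents that add atoms: tert-butyldimethylsilyl chloride, CC(C)(C)[Si](C)(C)Cl
Why: Silylation of the primary alcohol gives the bulky silyloxymethyl group that directs the ring closure and survives the later organometallic steps.

Step 11
Reactants: 16 tris-TBS ether as named in step 10
Product: 17 4-bromo-2-[(2R)-1-[(tert-butyldimethylsilyl)oxy]-3-(4-hydroxy-3-methoxyphenyl)propan-2-yl]-6-methoxyphenol
Conditions: K2CO3, MeOH/THF, rt
Reagents that add atoms: none
Why: Methanolysis of the two aryl silyl ethers, whose phenoxides are good leaving groups at silicon; the alkyl TBS ether is stable to carbonate in methanol.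

Step 12
Reactants: 17 4-bromo-2-[(2R)-1-[(tert-butyldimethylsilyl)oxy]-3-(4-hydroxy-3-methoxyphenyl)propan-2-yl]-6-methoxyphenol
Product: 19 4-[(2S,3R)-5-bromo-3-{[(tert-butyldimethylsilyl)oxy]methyl}-7-methoxy-2,3-dihydro-1-benzofuran-2-yl]-2-methoxyphenol, via quinone methide 18 (not isolated)
Conditions: Ag2O (1.1 equiv), CH2Cl2, rt, dark
Reagents that add atoms: none
Why: Ag2O (monovalent silver, reduced to zerovalent silver) takes two electrons and two protons from the 4-alkyl-2-methoxyphenol unit of ring E, through the phenoxyl radical, and gives para-quinone methide 18; the ring C phenol then adds through oxygen to the exocyclic methide carbon in a 1,6-conjugate addition that forms the C2–O bond and restores the aromaticity of ring E. The closest known reaction type is the Ag2O coupling of 4-alkenyl- and 4-alkyl-2-methoxyphenols to phenylcoumarans, whose last event is this same intramolecular capture of a para-quinone methide by a neighbouring phenol. Ring D closes in the 5-exo-trig mode, the attacked π bond lying outside the new ring. The new centre C2 is controlled by the auxiliary-derived centre C3: in the envelope transition state the guaiacyl group takes the side away from the silyloxymethyl group, and because the addition is reversible for a para-hydroxyphenyl group the trans (2S,3R) isomer should also be the thermodynamic product. The step needs oxidation at ring E and not at ring C; ring C carries bromine para to its oxygen, so it has no para benzylic hydrogen, it is the less electron-rich phenol, and its only benzylic hydrogen is the hindered ortho methine, so an ortho-quinone methide that would erase C3 is disfavoured. It also needs ring closure to outrun tautomerisation of 18 to a stilbene, which the intramolecular five-membered delivery of the nucleophile should secure, and the near-stoichiometric charge of oxidant limits further dehydrogenation of 19 to the benzofuran.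

Step 13
Reactants: 19 4-[(2S,3R)-5-bromo-3-{[(tert-butyldimethylsilyl)oxy]methyl}-7-methoxy-2,3-dihydro-1-benzofuran-2-yl]-2-methoxyphenol
Product: 20 {4-[(2S,3R)-5-bromo-3-{[(tert-butyldimethylsilyl)oxy]methyl}-7-methoxy-2,3-dihydro-1-benzofuran-2-yl]-2-methoxyphenoxy}tri(propan-2-yl)silane
Conditions: TIPSCl, imidazole, DMF, rt
Reagents that add atoms: triisopropylsilyl chloride, CC(C)[Si](Cl)(C(C)C)C(C)C
Why: Silylation of the ring E phenol; the TIPS ether is chosen as the aryl silyl ether most resistant to the organometallic and dealkoxycarbonylation steps, and it stops re-opening of ring D through the phenoxide.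

Step 14
Reactants: 21 dimethyl malonate; 22 (R)-epichlorohydrin
Product: 24 methyl (1S,5R)-2-oxo-3-oxabicyclo[3.1.0]hexane-1-carboxylate, via cyclopropane hydroxy diester 23 (not isolated)
Conditions: NaOMe, MeOH, 0 °C → reflux
Reagents that add atoms: none
Why: Malonate opens the epoxide at CH2, the alkoxide closes a new epoxide by loss of chloride, and 3-exo-tet ring closure with inversion gives the cyclopropane, whose hydroxymethyl group lactonises onto the cis ester; the configuration comes from 22.

Step 15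
Reactants: 20 aryl bromide as named in step 13; 24 methyl (1S,5R)-2-oxo-3-oxabicyclo[3.1.0]hexane-1-carboxylate
Product: 27 methyl (3S,4R)-4-({(2S,3R)-3-{[(tert-butyldimethylsilyl)oxy]methyl}-7-methoxy-2-[3-methoxy-4-(triisopropylsilyloxy)phenyl]-2,3-dihydro-1-benzofuran-5-yl}methyl)-2-oxooxolane-3-carboxylate, via aryllithium 25 (not isolated), via arylmagnesium bromide 26 (not isolated)
Conditions: t-BuLi (2 equiv), THF, −78 °C; MgBr2·OEt2, −78 → −30 °C; CuI (0.2 equiv), then 24, −40 → 0 °C; NH4Cl (aq)
Reagents that add atoms: none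
Why: Bromine–lithium exchange, transmetalation to magnesium and CuI-catalysed homoconjugate addition open the doubly activated cyclopropane at its unsubstituted CH2; C5 of 24 becomes the lactone β-carbon with no bond to it broken.

Step 16
Reactants: 27 lactone ester as named in step 15
Product: 28 (4R)-4-({(2S,3R)-3-{[(tert-butyldimethylsilyl)oxy]methyl}-7-methoxy-2-[3-methoxy-4-(triisopropylsilyloxy)phenyl]-2,3-dihydro-1-benzofuran-5-yl}methyl)oxolan-2-one
Conditions: LiCl, H2O, DMSO, 130 °C
Reagents that add atoms: none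
Why: Krapcho dealkoxycarbonylation; chloride removes the ester methyl group and the malonate-type carboxylate loses CO2, which also removes the labile α-centre.

Step 17
Reactants: 29 methyl vanillate (methyl 4-hydroxy-3-methoxybenzoate); 30 bromoacetic acid
Product: 31 2-[2-methoxy-4-(methoxycarbonyl)phenoxy]acetic acid
Conditions: NaH (2.2 equiv), THF/DMF, 0 → 60 °C; then HCl (aq)
Reagents that add atoms: none
Why: Williamson ether synthesis between the phenoxide and the bromoacetate carboxylate; the aryl methyl ester, the latent benzylic carbon of ring B, is inert to NaH.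

Step 18
Reactants: 31 2-[2-methoxy-4-(methoxycarbonyl)phenoxy]acetic acid; 10 (R)-4-benzyl-2-oxazolidinone
Product: 33 methyl 4-{2-[(4R)-4-benzyl-2-oxooxazolidin-3-yl]-2-oxoethoxy}-3-methoxybenzoate, via mixed pivalic anhydride 32 (not isolated)
Conditions: PivCl, Et3N, THF, −20 °C; then LiCl, 10, rt
Reagents that add atoms: none
Why: N-acylation of the auxiliary through the mixed pivalic anhydride, as in step 7.

Step 19
Reactants: 33 methyl 4-{2-[(4R)-4-benzyl-2-oxooxazolidin-3-yl]-2-oxoethoxy}-3-methoxybenzoate; 2 4-[(tert-butyldimethylsilyl)oxy]-3-methoxybenzaldehyde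
Product: 35 methyl 4-{[(2R,3S)-1-[(4R)-4-benzyl-2-oxooxazolidin-3-yl]-3-{4-[(tert-butyldimethylsilyl)oxy]-3-methoxyphenyl}-3-hydroxy-1-oxopropan-2-yl]oxy}-3-methoxybenzoate, via dibutylboron enolate 34 (not isolated)
Conditions: Bu2BOTf, i-Pr2NEt, CH2Cl2, −78 → 0 °C; then 2, −78 → 0 °C; then pH 7 buffer, MeOH, H2O2, 0 °C
Reagents that add atoms: none
Why: Evans syn aldol addition of the Z-boron enolate through a Zimmerman–Traxler chair with the auxiliary dipole opposed; the (R)-auxiliary sets C8 (2R in the imide, 8S later) and gives the threo relationship, of which only C8 is kept.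

Step 20
Reactants: 35 aldol adduct as named in step 19
Product: 36 methyl 4-{[(1S,2S)-1-{4-[(tert-butyldimethylsilyl)oxy]-3-methoxyphenyl}-1,3-dihydroxypropan-2-yl]oxy}-3-methoxybenzoate
Conditions: LiBH4, MeOH (1 equiv), THF, 0 °C
Reagents that add atoms: none
Why: Reductive removal of the auxiliary; the imide is far more electrophilic than the electron-rich aryl methyl ester, which should survive at 0 °C.

Step 21
Reactants: 36 threo diol as named in step 20
Product: 37 methyl 4-{[(1S,2S)-3-[(tert-butyldimethylsilyl)oxy]-1-{4-[(tert-butyldimethylsilyl)oxy]-3-methoxyphenyl}-1-hydroxypropan-2-yl]oxy}-3-methoxybenzoate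
Conditions: TBSCl (1.05 equiv), imidazole, CH2Cl2, 0 °C
Reagents that add atoms: tert-butyldimethylsilyl chloride, CC(C)(C)[Si](C)(C)Cl
Why: Selective silylation of the primary hydroxyl over the hindered secondary benzylic one.

Step 22
Reactants: 37 threo alcohol as named in step 21
Product: 38 methyl 4-{[(2S)-3-[(tert-butyldimethylsilyl)oxy]-1-{4-[(tert-butyldimethylsilyl)oxy]-3-methoxyphenyl}-1-oxopropan-2-yl]oxy}-3-methoxybenzoate
Conditions: Dess–Martin periodinane, NaHCO3, CH2Cl2, 0 °C → rt
Reagents that add atoms: none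
Why: Dess–Martin oxidation of the benzylic alcohol erases the C7 configuration; the buffered, non-basic medium should leave the α-aryloxy centre C8 untouched, and the ketone is used without storage.

Step 23
Reactants: 38 α-aryloxy ketone as named in step 22
Product: 39 methyl 4-{[(1R,2S)-3-[(tert-butyldimethylsilyl)oxy]-1-{4-[(tert-butyldimethylsilyl)oxy]-3-methoxyphenyl}-1-hydroxypropan-2-yl]oxy}-3-methoxybenzoate
Conditions: Zn(BH4)2, Et2O, −40 → 0 °C
Reagents that add atoms: none
Why: Chelation-controlled (Cram chelate) reduction; zinc bridges the ketone oxygen and the α-aryloxy oxygen, helped by the ortho methoxy group, and hydride enters from the side of the α-hydrogen, which should give the anti (erythro, 7R,8S) alcohol. The silyl ether at C9 is a poor ligand and should not compete.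

Step 24
Reactants: 39 erythro alcohol as named in step 23
Product: 40 methyl 4-{[(1R,2S)-1,3-bis[(tert-butyldimethylsilyl)oxy]-1-{4-[(tert-butyldimethylsilyl)oxy]-3-methoxyphenyl}propan-2-yl]oxy}-3-methoxybenzoate
Conditions: TBSOTf, 2,6-lutidine, CH2Cl2, −78 → 0 °C
Reagents that add atoms: tert-butyldimethylsilyl trifluoromethanesulfonate, CC(C)(C)[Si](C)(C)OS(=O)(=O)C(F)(F)F
Why: The silyl triflate is needed for the hindered secondary benzylic alcohol; the hindered base prevents ionisation at C7.

Step 25
Reactants: 40 methyl ester as named in step 24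
Product: 41 (4-{[(1R,2S)-1,3-bis[(tert-butyldimethylsilyl)oxy]-1-{4-[(tert-butyldimethylsilyl)oxy]-3-methoxyphenyl}propan-2-yl]oxy}-3-methoxyphenyl)methanol
Conditions: i-Bu2AlH, CH2Cl2, −78 °C; potassium sodium tartrate (aq)
Reagents that add atoms: none
Why: Reduction of the aryl ester to the benzylic alcohol at low temperature; silyl ethers are unaffected.

Step 26
Reactants: 41 benzylic alcohol as named in step 25
Product: 42 {[(1R,2S)-2-[4-(bromomethyl)-2-methoxyphenoxy]-1-{4-[(tert-butyldimethylsilyl)oxy]-3-methoxyphenyl}propane-1,3-diyl]bis(oxy)}bis[tert-butyl(dimethyl)silane]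
Conditions: CBr4, PPh3, CH2Cl2, −20 → 0 °C
Reagents that add atoms: carbon tetrabromide, BrC(Br)(Br)Br
Why: Appel reaction under neutral conditions compatible with the three silyl ethers; the bromide is taken directly into step 27.

Step 27
Reactants: 28 lactone as named in step 16; 42 benzylic bromide as named in step 26
Product: 44 pentasilyl ether of the target (ring A O-TBS; C7 O-TBS; C9 O-TBS; benzofuran CH2O-TBS; ring E O-TIPS) with the (3R,4R)-trans lactone, via lithium enolate 43 (not isolated)
Conditions: LiN(SiMe3)2, THF, −78 °C; then 42, DMPU, −78 → −30 °C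
Reagents that add atoms: none
Why: Alkylation of the lactone enolate; the β-substituent shields one face, so the benzyl group should enter anti and give the trans (3R,4R) lactone, which is also the more stable epimer.

Step 28
Reactants: 44 pentasilyl ether as named in step 27
Product: 45 CNP0298853.1, (3R,4R)-3-[(4-{[(1R,2S)-1,3-dihydroxy-1-(4-hydroxy-3-methoxyphenyl)propan-2-yl]oxy}-3-methoxyphenyl)methyl]-4-{[(2S,3R)-2-(4-hydroxy-3-methoxyphenyl)-3-(hydroxymethyl)-7-methoxy-2,3-dihydro-1-benzofuran-5-yl]methyl}oxolan-2-one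
Conditions: Bu4NF, AcOH, THF, 0 °C → rt
Reagents that add atoms: none
Why: Fluoride cleaves the two aryl and three alkyl silyl ethers; acetic acid buffers the phenoxides so that neither quinone methide formation at C7 or C2 nor lactone opening should occur.

## Compound list

1 | vanillin (4-hydroxy-3-methoxybenzaldehyde) | COc1cc(C=O)ccc1O | starting material
2 | 4-[(tert-butyldimethylsilyl)oxy]-3-methoxybenzaldehyde | COc1cc(C=O)ccc1O[Si](C)(C)C(C)(C)C | intermediate
3 | {4-[(tert-butyldimethylsilyl)oxy]-3-methoxyphenyl}methanol | COc1cc(CO)ccc1O[Si](C)(C)C(C)(C)C | intermediate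
4 | [4-(bromomethyl)-2-methoxyphenoxy](tert-butyl)dimethylsilane | COc1cc(CBr)ccc1O[Si](C)(C)C(C)(C)C | intermediate
5 | 5-bromo-2-hydroxy-3-methoxybenzaldehyde | COc1cc(Br)cc(C=O)c1O | starting material
6 | 5-bromo-2-[(tert-butyldimethylsilyl)oxy]-3-methoxybenzaldehyde | COc1cc(Br)cc(C=O)c1O[Si](C)(C)C(C)(C)C | intermediate
7 | [4-bromo-2-methoxy-6-(2-methoxyethenyl)phenoxy](tert-butyl)dimethylsilane, E/Z mixture | COC=Cc1cc(Br)cc(OC)c1O[Si](C)(C)C(C)(C)C | intermediate
8 | 2-{5-bromo-2-[(tert-butyldimethylsilyl)oxy]-3-methoxyphenyl}acetaldehyde | O=CCc1cc(Br)cc(OC)c1O[Si](C)(C)C(C)(C)C | intermediate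
9 | 2-{5-bromo-2-[(tert-butyldimethylsilyl)oxy]-3-methoxyphenyl}acetic acid | OC(=O)Cc1cc(Br)cc(OC)c1O[Si](C)(C)C(C)(C)C | intermediate
10 | (R)-4-benzyl-2-oxazolidinone | O=C1N[C@H](Cc2ccccc2)CO1 | starting material
11 | mixed anhydride of 9 with pivalic acid | CC(C)(C)C(=O)OC(=O)Cc1cc(Br)cc(OC)c1O[Si](C)(C)C(C)(C)C | intermediate
12 | (4R)-4-benzyl-3-(2-{5-bromo-2-[(tert-butyldimethylsilyl)oxy]-3-methoxyphenyl}acetyl)oxazolidin-2-one | O=C(Cc1cc(Br)cc(OC)c1O[Si](C)(C)C(C)(C)C)N1[C@H](Cc2ccccc2)COC1=O | intermediate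
13 | sodium (Z)-enolate of 12 | [Na+].[O-]/C(=C\c1cc(Br)cc(OC)c1O[Si](C)(C)C(C)(C)C)N1[C@H](Cc2ccccc2)COC1=O | intermediate
14 | (4R)-4-benzyl-3-[(2R)-2-{5-bromo-2-[(tert-butyldimethylsilyl)oxy]-3-methoxyphenyl}-3-{4-[(tert-butyldimethylsilyl)oxy]-3-methoxyphenyl}propanoyl]oxazolidin-2-one | O=C([C@H](Cc1ccc(O[Si](C)(C)C(C)(C)C)c(OC)c1)c1cc(Br)cc(OC)c1O[Si](C)(C)C(C)(C)C)N1[C@H](Cc2ccccc2)COC1=O | intermediate
15 | (2R)-2-{5-bromo-2-[(tert-butyldimethylsilyl)oxy]-3-methoxyphenyl}-3-{4-[(tert-butyldimethylsilyl)oxy]-3-methoxyphenyl}propan-1-ol | OC[C@H](Cc1ccc(O[Si](C)(C)C(C)(C)C)c(OC)c1)c1cc(Br)cc(OC)c1O[Si](C)(C)C(C)(C)C | intermediate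
16 | tert-butyl{[(2R)-2-{5-bromo-2-[(tert-butyldimethylsilyl)oxy]-3-methoxyphenyl}-3-{4-[(tert-butyldimethylsilyl)oxy]-3-methoxyphenyl}propyl]oxy}dimethylsilane | CC(C)(C)[Si](C)(C)OC[C@H](Cc1ccc(O[Si](C)(C)C(C)(C)C)c(OC)c1)c1cc(Br)cc(OC)c1O[Si](C)(C)C(C)(C)C | intermediate
17 | 4-bromo-2-[(2R)-1-[(tert-butyldimethylsilyl)oxy]-3-(4-hydroxy-3-methoxyphenyl)propan-2-yl]-6-methoxyphenol | Oc1c(OC)cc(Br)cc1[C@H](CO[Si](C)(C)C(C)(C)C)Cc1ccc(O)c(OC)c1 | intermediate
18 | 4-[(2R)-2-(5-bromo-2-hydroxy-3-methoxyphenyl)-3-[(tert-butyldimethylsilyl)oxy]propylidene]-2-methoxycyclohexa-2,5-dien-1-one (para-quinone methide of ring E) | Oc1c(OC)cc(Br)cc1[C@H](CO[Si](C)(C)C(C)(C)C)C=C1C=CC(=O)C(OC)=C1 | intermediate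
19 | 4-[(2S,3R)-5-bromo-3-{[(tert-butyldimethylsilyl)oxy]methyl}-7-methoxy-2,3-dihydro-1-benzofuran-2-yl]-2-methoxyphenol | Brc1cc(OC)c2c(c1)[C@H](CO[Si](C)(C)C(C)(C)C)[C@@H](c1ccc(O)c(OC)c1)O2 | intermediate
20 | {4-[(2S,3R)-5-bromo-3-{[(tert-butyldimethylsilyl)oxy]methyl}-7-methoxy-2,3-dihydro-1-benzofuran-2-yl]-2-methoxyphenoxy}tri(propan-2-yl)silane | Brc1cc(OC)c2c(c1)[C@H](CO[Si](C)(C)C(C)(C)C)[C@@H](c1ccc(O[Si](C(C)C)(C(C)C)C(C)C)c(OC)c1)O2 | intermediate
21 | dimethyl malonate | COC(=O)CC(=O)OC | starting material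
22 | (R)-epichlorohydrin | ClC[C@H]1CO1 | starting material
23 | dimethyl (2R)-2-(hydroxymethyl)cyclopropane-1,1-dicarboxylate (formed as its sodium alkoxide) | COC(=O)C1(C(=O)OC)C[C@H]1CO | intermediate
24 | methyl (1S,5R)-2-oxo-3-oxabicyclo[3.1.0]hexane-1-carboxylate | COC(=O)[C@]12C[C@H]1COC2=O | intermediate
25 | aryllithium from 20 (lithium in place of bromine) | [Li]c1cc(OC)c2c(c1)[C@H](CO[Si](C)(C)C(C)(C)C)[C@@H](c1ccc(O[Si](C(C)C)(C(C)C)C(C)C)c(OC)c1)O2 | intermediate
26 | arylmagnesium bromide from 25 | Br[Mg]c1cc(OC)c2c(c1)[C@H](CO[Si](C)(C)C(C)(C)C)[C@@H](c1ccc(O[Si](C(C)C)(C(C)C)C(C)C)c(OC)c1)O2 | intermediate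
27 | methyl (3S,4R)-4-({(2S,3R)-3-{[(tert-butyldimethylsilyl)oxy]methyl}-7-methoxy-2-[3-methoxy-4-(triisopropylsilyloxy)phenyl]-2,3-dihydro-1-benzofuran-5-yl}methyl)-2-oxooxolane-3-carboxylate (trans epimer drawn) | COC(=O)[C@H]1C(=O)OC[C@@H]1Cc1cc(OC)c2c(c1)[C@H](CO[Si](C)(C)C(C)(C)C)[C@@H](c1ccc(O[Si](C(C)C)(C(C)C)C(C)C)c(OC)c1)O2 | intermediate
28 | (4R)-4-({(2S,3R)-3-{[(tert-butyldimethylsilyl)oxy]methyl}-7-methoxy-2-[3-methoxy-4-(triisopropylsilyloxy)phenyl]-2,3-dihydro-1-benzofuran-5-yl}methyl)oxolan-2-one | O=C1C[C@@H](Cc2cc(OC)c3c(c2)[C@H](CO[Si](C)(C)C(C)(C)C)[C@@H](c2ccc(O[Si](C(C)C)(C(C)C)C(C)C)c(OC)c2)O3)CO1 | intermediate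
29 | methyl vanillate (methyl 4-hydroxy-3-methoxybenzoate) | COC(=O)c1ccc(O)c(OC)c1 | starting material
30 | bromoacetic acid | OC(=O)CBr | starting material
31 | 2-[2-methoxy-4-(methoxycarbonyl)phenoxy]acetic acid | COC(=O)c1ccc(OCC(=O)O)c(OC)c1 | intermediate
32 | mixed anhydride of 31 with pivalic acid | COC(=O)c1ccc(OCC(=O)OC(=O)C(C)(C)C)c(OC)c1 | intermediate
33 | methyl 4-{2-[(4R)-4-benzyl-2-oxooxazolidin-3-yl]-2-oxoethoxy}-3-methoxybenzoate | COC(=O)c1ccc(OCC(=O)N2[C@H](Cc3ccccc3)COC2=O)c(OC)c1 | intermediate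
34 | dibutylboron (Z)-enolate of 33 | CCCCB(CCCC)O/C(=C\Oc1ccc(C(=O)OC)cc1OC)N1[C@H](Cc2ccccc2)COC1=O | intermediate
35 | methyl 4-{[(2R,3S)-1-[(4R)-4-benzyl-2-oxooxazolidin-3-yl]-3-{4-[(tert-butyldimethylsilyl)oxy]-3-methoxyphenyl}-3-hydroxy-1-oxopropan-2-yl]oxy}-3-methoxybenzoate | COC(=O)c1ccc(O[C@@H](C(=O)N2[C@H](Cc3ccccc3)COC2=O)[C@@H](O)c2ccc(O[Si](C)(C)C(C)(C)C)c(OC)c2)c(OC)c1 | intermediate
36 | methyl 4-{[(1S,2S)-1-{4-[(tert-butyldimethylsilyl)oxy]-3-methoxyphenyl}-1,3-dihydroxypropan-2-yl]oxy}-3-methoxybenzoate | COC(=O)c1ccc(O[C@@H](CO)[C@@H](O)c2ccc(O[Si](C)(C)C(C)(C)C)c(OC)c2)c(OC)c1 | intermediate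
37 | methyl 4-{[(1S,2S)-3-[(tert-butyldimethylsilyl)oxy]-1-{4-[(tert-butyldimethylsilyl)oxy]-3-methoxyphenyl}-1-hydroxypropan-2-yl]oxy}-3-methoxybenzoate | COC(=O)c1ccc(O[C@@H](CO[Si](C)(C)C(C)(C)C)[C@@H](O)c2ccc(O[Si](C)(C)C(C)(C)C)c(OC)c2)c(OC)c1 | intermediate
38 | methyl 4-{[(2S)-3-[(tert-butyldimethylsilyl)oxy]-1-{4-[(tert-butyldimethylsilyl)oxy]-3-methoxyphenyl}-1-oxopropan-2-yl]oxy}-3-methoxybenzoate | COC(=O)c1ccc(O[C@@H](CO[Si](C)(C)C(C)(C)C)C(=O)c2ccc(O[Si](C)(C)C(C)(C)C)c(OC)c2)c(OC)c1 | intermediate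
39 | methyl 4-{[(1R,2S)-3-[(tert-butyldimethylsilyl)oxy]-1-{4-[(tert-butyldimethylsilyl)oxy]-3-methoxyphenyl}-1-hydroxypropan-2-yl]oxy}-3-methoxybenzoate | COC(=O)c1ccc(O[C@@H](CO[Si](C)(C)C(C)(C)C)[C@H](O)c2ccc(O[Si](C)(C)C(C)(C)C)c(OC)c2)c(OC)c1 | intermediate
40 | methyl 4-{[(1R,2S)-1,3-bis[(tert-butyldimethylsilyl)oxy]-1-{4-[(tert-butyldimethylsilyl)oxy]-3-methoxyphenyl}propan-2-yl]oxy}-3-methoxybenzoate | COC(=O)c1ccc(O[C@@H](CO[Si](C)(C)C(C)(C)C)[C@H](O[Si](C)(C)C(C)(C)C)c2ccc(O[Si](C)(C)C(C)(C)C)c(OC)c2)c(OC)c1 | intermediate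
41 | (4-{[(1R,2S)-1,3-bis[(tert-butyldimethylsilyl)oxy]-1-{4-[(tert-butyldimethylsilyl)oxy]-3-methoxyphenyl}propan-2-yl]oxy}-3-methoxyphenyl)methanol | OCc1ccc(O[C@@H](CO[Si](C)(C)C(C)(C)C)[C@H](O[Si](C)(C)C(C)(C)C)c2ccc(O[Si](C)(C)C(C)(C)C)c(OC)c2)c(OC)c1 | intermediate
42 | {[(1R,2S)-2-[4-(bromomethyl)-2-methoxyphenoxy]-1-{4-[(tert-butyldimethylsilyl)oxy]-3-methoxyphenyl}propane-1,3-diyl]bis(oxy)}bis[tert-butyl(dimethyl)silane] | BrCc1ccc(O[C@@H](CO[Si](C)(C)C(C)(C)C)[C@H](O[Si](C)(C)C(C)(C)C)c2ccc(O[Si](C)(C)C(C)(C)C)c(OC)c2)c(OC)c1 | intermediate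
43 | lithium enolate of 28 | [Li]OC1=C[C@@H](Cc2cc(OC)c3c(c2)[C@H](CO[Si](C)(C)C(C)(C)C)[C@@H](c2ccc(O[Si](C(C)C)(C(C)C)C(C)C)c(OC)c2)O3)CO1 | intermediate
44 | (3R,4R)-3-[(4-{[(1R,2S)-1,3-bis[(tert-butyldimethylsilyl)oxy]-1-{4-[(tert-butyldimethylsilyl)oxy]-3-methoxyphenyl}propan-2-yl]oxy}-3-methoxyphenyl)methyl]-4-({(2S,3R)-3-{[(tert-butyldimethylsilyl)oxy]methyl}-7-methoxy-2-[3-methoxy-4-(triisopropylsilyloxy)phenyl]-2,3-dihydro-1-benzofuran-5-yl}methyl)oxolan-2-one | COc1cc([C@@H](O[Si](C)(C)C(C)(C)C)[C@H](CO[Si](C)(C)C(C)(C)C)Oc2ccc(C[C@H]3C(=O)OC[C@@H]3Cc3cc(OC)c4c(c3)[C@H](CO[Si](C)(C)C(C)(C)C)[C@@H](c3ccc(O[Si](C(C)C)(C(C)C)C(C)C)c(OC)c3)O4)cc2OC)ccc1O[Si](C)(C)C(C)(C)C | intermediate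
45 | CNP0298853.1, (3R,4R)-3-[(4-{[(1R,2S)-1,3-dihydroxy-1-(4-hydroxy-3-methoxyphenyl)propan-2-yl]oxy}-3-methoxyphenyl)methyl]-4-{[(2S,3R)-2-(4-hydroxy-3-methoxyphenyl)-3-(hydroxymethyl)-7-methoxy-2,3-dihydro-1-benzofuran-5-yl]methyl}oxolan-2-one | COc1cc([C@@H](O)[C@H](CO)Oc2ccc(C[C@H]3C(=O)OC[C@@H]3Cc3cc(OC)c4c(c3)[C@H](CO)[C@@H](c3ccc(O)c(OC)c3)O4)cc2OC)ccc1O | target

## Step count and least certain steps

Total step count: 28. Longest linear sequence: 14 steps (steps 4–13, 15, 16, 27, 28, from 5). The ring B branch is 12 steps (17–28), and 24 is made in one step.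

**Step 12 (key step).**
- What may go wrong: further dehydrogenation of the product, since 19 still has a para-hydroxybenzylic hydrogen at C2 and can pass to the 2-arylbenzofuran; tautomerisation of quinone methide 18 to a stilbene before ring closure, with loss of the C3 centre; oxidation at ring C through an ortho-quinone methide.
- Fallback (the same quinone methide reached without an oxidant): it sets out from acid 9 and comes back at 19. Acid 9 is loaded onto (S)-4-benzyl-2-oxazolidinone (PivCl, Et3N, LiCl) to give the (4S)-arylacetyl imide F1. The enantiomeric auxiliary is needed because the boron aldol places the electrophile on the enolate face opposite to that used in alkylation. Evans syn aldol addition of its dibutylboron enolate to aldehyde 2 gives the (2S,3S)-aldol adduct F2. LiBH4 gives the (1S,2R)-diol F3, TBSCl and imidazole silylate the primary hydroxyl to the mono-silyl ether F4, and K2CO3 in methanol frees both phenols to give the para-hydroxybenzylic alcohol F5. Loss of water from F5 (PPTS, CH2Cl2, if it has not already occurred under carbonate) gives 18, which closes to 19 as in step 12.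

**Step 23.**
- What may go wrong: poor facial selectivity if the reduction runs through the open Felkin–Anh arrangement instead of the zinc chelate (an aryl ether oxygen is a weak donor), which would return the threo alcohol; partial epimerisation of 38 at C8 before reduction.
- Fallback (inversion by substitution instead of oxidation and reduction): it sets out from 37 and comes back at 39, bypassing 38. Mitsunobu reaction of 37 with chloroacetic acid (PPh3, DIAD, toluene, 0 °C) gives the inverted (1R,2S)-chloroacetate F6. Thiourea with NaHCO3 in ethanol removes the chloroacetyl group under nearly neutral conditions, which spare the aryl silyl ether and the methyl ester.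

**Step 16.**
- What may go wrong: loss of the aryl TIPS ether in the hot medium, which turns basic as hydrogencarbonate forms, followed by opening of ring D through the ring E phenoxide; opening of the lactone by chloride.
- Fallback (hydrogenolytic instead of nucleophilic ester removal): it sets out from 20 and 22 and comes back at 28. Dibenzyl malonate and 22 (NaH, THF, then heat) give benzyl (1R,5R)-2-oxo-3-oxabicyclo[3.1.0]hexane-1-carboxylate F7. Arylmagnesium bromide 26, made from 20 as in step 15, opens it to the benzyl ester F8. H2 over Pd/C in ethyl acetate gives the malonic-type acid F9, which loses CO2 on warming in toluene.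

**Step 27.**
- What may go wrong: ionisation or elimination of the electron-rich benzylic bromide before it is captured; proton exchange between product and enolate leading to double alkylation; incomplete conversion of two valuable partners.
- Fallback (aldol condensation and reduction instead of alkylation): it sets out from 41 and 28 and comes back at 44. MnO2 oxidises 41 to the aldehyde F10. Enolate 43 adds to it to give the β-hydroxy lactone F11 (mixture at the carbinol carbon). MsCl and Et3N followed by DBU give the (E)-benzylidene lactone F12. Conjugate reduction (NiCl2·6H2O, NaBH4, MeOH/THF, 0 °C) and equilibration with DBU to the more stable trans lactone give 44.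

## Further compounds

F1 | step 12 | (4S)-4-benzyl-3-(2-{5-bromo-2-[(tert-butyldimethylsilyl)oxy]-3-methoxyphenyl}acetyl)oxazolidin-2-one | O=C(Cc1cc(Br)cc(OC)c1O[Si](C)(C)C(C)(C)C)N1[C@@H](Cc2ccccc2)COC1=O
F2 | step 12 | (4S)-4-benzyl-3-[(2S,3S)-2-{5-bromo-2-[(tert-butyldimethylsilyl)oxy]-3-methoxyphenyl}-3-{4-[(tert-butyldimethylsilyl)oxy]-3-methoxyphenyl}-3-hydroxypropanoyl]oxazolidin-2-one | O=C([C@H]([C@H](O)c1ccc(O[Si](C)(C)C(C)(C)C)c(OC)c1)c1cc(Br)cc(OC)c1O[Si](C)(C)C(C)(C)C)N1[C@@H](Cc2ccccc2)COC1=O
F3 | step 12 | (1S,2R)-2-{5-bromo-2-[(tert-butyldimethylsilyl)oxy]-3-methoxyphenyl}-1-{4-[(tert-butyldimethylsilyl)oxy]-3-methoxyphenyl}propane-1,3-diol | OC[C@H]([C@H](O)c1ccc(O[Si](C)(C)C(C)(C)C)c(OC)c1)c1cc(Br)cc(OC)c1O[Si](C)(C)C(C)(C)C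
F4 | step 12 | (1S,2R)-2-{5-bromo-2-[(tert-butyldimethylsilyl)oxy]-3-methoxyphenyl}-3-[(tert-butyldimethylsilyl)oxy]-1-{4-[(tert-butyldimethylsilyl)oxy]-3-methoxyphenyl}propan-1-ol | CC(C)(C)[Si](C)(C)OC[C@H]([C@H](O)c1ccc(O[Si](C)(C)C(C)(C)C)c(OC)c1)c1cc(Br)cc(OC)c1O[Si](C)(C)C(C)(C)C
F5 | step 12 | 4-bromo-2-[(1S,2R)-3-[(tert-butyldimethylsilyl)oxy]-1-hydroxy-1-(4-hydroxy-3-methoxyphenyl)propan-2-yl]-6-methoxyphenol | CC(C)(C)[Si](C)(C)OC[C@H]([C@H](O)c1ccc(O)c(OC)c1)c1cc(Br)cc(OC)c1O
F6 | step 23 | methyl 4-{[(1R,2S)-3-[(tert-butyldimethylsilyl)oxy]-1-{4-[(tert-butyldimethylsilyl)oxy]-3-methoxyphenyl}-1-(2-chloroacetoxy)propan-2-yl]oxy}-3-methoxybenzoate | COC(=O)c1ccc(O[C@@H](CO[Si](C)(C)C(C)(C)C)[C@H](OC(=O)CCl)c2ccc(O[Si](C)(C)C(C)(C)C)c(OC)c2)c(OC)c1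
F7 | step 16 | benzyl (1R,5R)-2-oxo-3-oxabicyclo[3.1.0]hexane-1-carboxylate | O=C(OCc1ccccc1)[C@]12C[C@H]1COC2=O
F8 | step 16 | benzyl (3R,4R)-4-({(2S,3R)-3-{[(tert-butyldimethylsilyl)oxy]methyl}-7-methoxy-2-[3-methoxy-4-(triisopropylsilyloxy)phenyl]-2,3-dihydro-1-benzofuran-5-yl}methyl)-2-oxooxolane-3-carboxylate (trans epimer drawn) | O=C(OCc1ccccc1)[C@H]1C(=O)OC[C@@H]1Cc1cc(OC)c2c(c1)[C@H](CO[Si](C)(C)C(C)(C)C)[C@@H](c1ccc(O[Si](C(C)C)(C(C)C)C(C)C)c(OC)c1)O2
F9 | step 16 | (3S,4R)-4-({(2S,3R)-3-{[(tert-butyldimethylsilyl)oxy]methyl}-7-methoxy-2-[3-methoxy-4-(triisopropylsilyloxy)phenyl]-2,3-dihydro-1-benzofuran-5-yl}methyl)-2-oxooxolane-3-carboxylic acid (trans epimer drawn) | OC(=O)[C@H]1C(=O)OC[C@@H]1Cc1cc(OC)c2c(c1)[C@H](CO[Si](C)(C)C(C)(C)C)[C@@H](c1ccc(O[Si](C(C)C)(C(C)C)C(C)C)c(OC)c1)O2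
F10 | step 27 | 4-{[(1R,2S)-1,3-bis[(tert-butyldimethylsilyl)oxy]-1-{4-[(tert-butyldimethylsilyl)oxy]-3-methoxyphenyl}propan-2-yl]oxy}-3-methoxybenzaldehyde | O=Cc1ccc(O[C@@H](CO[Si](C)(C)C(C)(C)C)[C@H](O[Si](C)(C)C(C)(C)C)c2ccc(O[Si](C)(C)C(C)(C)C)c(OC)c2)c(OC)c1
F11 | step 27 | aldol adduct of 43 with F10: analogue of 44 with CH(OH) in place of the ring B benzylic CH2, (3S,4R) in the lactone, carbinol carbon as a mixture | COc1cc([C@@H](O[Si](C)(C)C(C)(C)C)[C@H](CO[Si](C)(C)C(C)(C)C)Oc2ccc(C(O)[C@H]3C(=O)OC[C@@H]3Cc3cc(OC)c4c(c3)[C@H](CO[Si](C)(C)C(C)(C)C)[C@@H](c3ccc(O[Si](C(C)C)(C(C)C)C(C)C)c(OC)c3)O4)cc2OC)ccc1O[Si](C)(C)C(C)(C)C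
F12 | step 27 | (E)-benzylidene lactone: analogue of 44 with a C=C bond between the ring B benzylic carbon and the lactone α-carbon, (4R) | COc1cc([C@@H](O[Si](C)(C)C(C)(C)C)[C@H](CO[Si](C)(C)C(C)(C)C)Oc2ccc(/C=C3/C(=O)OC[C@@H]3Cc3cc(OC)c4c(c3)[C@H](CO[Si](C)(C)C(C)(C)C)[C@@H](c3ccc(O[Si](C(C)C)(C(C)C)C(C)C)c(OC)c3)O4)cc2OC)ccc1O[Si](C)(C)C(C)(C)C
A1 | alternative 1 | trans,trans 3-benzyl-4-(2-aryl-1,3-dithian-2-yl)-5-menthyloxy lactone (product of the three-component coupling) | COc1cc([C@@H](O[Si](C)(C)C(C)(C)C)[C@H](CO[Si](C)(C)C(C)(C)C)Oc2ccc(C[C@H]3C(=O)O[C@@H](O[C@@H]4C[C@H](C)CC[C@H]4C(C)C)[C@@H]3C3(SCCCS3)c3cc(OC)c4c(c3)[C@H](CO[Si](C)(C)C(C)(C)C)[C@@H](c3ccc(O[Si](C(C)C)(C(C)C)C(C)C)c(OC)c3)O4)cc2OC)ccc1O[Si](C(C)C)(C(C)C)C(C)C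
A2 | alternative 1 | (5R)-5-{[(1R,2S,5R)-5-methyl-2-(propan-2-yl)cyclohexyl]oxy}furan-2(5H)-one (menthyloxybutenolide) | O=C1C=C[C@H](O[C@@H]2C[C@H](C)CC[C@H]2C(C)C)O1
A3 | alternative 1 | 2-{(2S,3R)-3-{[(tert-butyldimethylsilyl)oxy]methyl}-7-methoxy-2-[3-methoxy-4-(triisopropylsilyloxy)phenyl]-2,3-dihydro-1-benzofuran-5-yl}-1,3-dithiane | C1CSC(SC1)c1cc(OC)c2c(c1)[C@H](CO[Si](C)(C)C(C)(C)C)[C@@H](c1ccc(O[Si](C(C)C)(C(C)C)C(C)C)c(OC)c1)O2
A4 | alternative 2 | methyl (2S,3S)-5-bromo-7-methoxy-2-[3-methoxy-4-(triisopropylsilyloxy)phenyl]-2,3-dihydro-1-benzofuran-3-carboxylate (trans) | Brc1cc(OC)c2c(c1)[C@H](C(=O)OC)[C@@H](c1ccc(O[Si](C(C)C)(C(C)C)C(C)C)c(OC)c1)O2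
A5 | alternative 2 | methyl 2-(5-bromo-3-methoxy-2-{[3-methoxy-4-(triisopropylsilyloxy)phenyl]methoxy}phenyl)-2-diazoacetate | COC(=O)C(=[N+]=[N-])c1cc(Br)cc(OC)c1OCc1ccc(O[Si](C(C)C)(C(C)C)C(C)C)c(OC)c1
A6 | alternative 3 | (4R)-4-(dihydrobenzofuran-5-ylmethyl)oxolan-2-one, identical with 28 | O=C1C[C@@H](Cc2cc(OC)c3c(c2)[C@H](CO[Si](C)(C)C(C)(C)C)[C@@H](c2ccc(O[Si](C(C)C)(C(C)C)C(C)C)c(OC)c2)O3)CO1
A7 | alternative 3 | 3-({(2S,3R)-3-{[(tert-butyldimethylsilyl)oxy]methyl}-7-methoxy-2-[3-methoxy-4-(triisopropylsilyloxy)phenyl]-2,3-dihydro-1-benzofuran-5-yl}methyl)cyclobutan-1-one | O=C1CC(Cc2cc(OC)c3c(c2)[C@H](CO[Si](C)(C)C(C)(C)C)[C@@H](c2ccc(O[Si](C(C)C)(C(C)C)C(C)C)c(OC)c2)O3)C1
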